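## The problem

The target is a 2,3-dihydro-4H-furo[3,2-c]pyran-4-one. A dihydrofuran (ring A: O1, C2, C3, C3a, C7a) is fused across C3a–C7a to a 2-pyranone (ring B: C3a, C4, O5, C6, C7, C7a). C2 carries a catechol, C3 carries a second 4-hydroxy-2-pyranone (ring C, joined through C6'), and C6 carries an (E)-4-hydroxystyryl arm.

The only stereocentres are the adjacent C2 and C3, trans and both S. The trans relation is the more stable one and should come almost free. The absolute configuration is the real task, and with no third stereocentre to relay from it has to come from a reagent.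

C3 is the centre that holds. C2 is a benzylic ether para to a phenol, with a vinylogous carboxylate as leaving group. Base (through a quinone methide) or acid (through the benzylic cation) can open and reclose C2–O1, so C3 can correct C2 to trans, but C2 cannot correct C3.

Several groups will not survive rough treatment:
- the catechol, above all as its anion, is oxidised;
- both 2-pyranones are opened by hydroxide or alkoxide;
- the styryl diene is sensitive to light and oxidants;
- the enol of ring C is acidic and strongly C-nucleophilic at C3', so it condenses with any aldehyde.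

The skeleton should therefore be complete before the four hydroxyl groups are freed, and the unmasking should be one mild, non-oxidising operation.

The feature that makes the key step possible is this. C3 stands at the aldehyde oxidation level between C3a, the nucleophilic carbon of a 4-hydroxy-2-pyranone, and C6' of ring C. C2 is a benzylic carbon bonded to O1, the enol oxygen of that same hydroxypyranone. Ring A is thus the sum of a C–C–O unit of ring B, an aldehyde carbon and a benzylic ylide carbon.

## Retrosynthesis

**Target 21 to protected 20.** No skeletal bond is cut; four O–protecting-group bonds are. The three phenols are carried as tert-butyldimethylsilyl ethers and the ring C enol as a 2-(trimethylsilyl)ethyl ether. This alkyl ether survives oxidation and base, and fluoride removes it together with the silyl ethers. It releases only ethene and a fluorosilane, whereas an alkoxymethyl acetal would release formaldehyde, which the freed C3' of ring C would capture. The forward step must be a single, buffered desilylation.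

**20 to styrylpyranone 5, pyranone aldehyde 7 and thiolanium salt 15.** C3–C3a, C2–C3 and O1–C2 are cut; C3a–C7a and C7a–O1 stay in 5. Against the neighbouring cuts (opening ring B, or adding ring C or the styryl arm after ring A), this one leaves nothing to build after the ring closure. It divides the molecule into three pieces, each two to four steps from commodity chemicals, and makes the ring and both stereocentres in one operation.

The forward reaction has to meet four demands:
- The aldehyde must be consumed before the benzylic ylide is released, because such ylides epoxidise aldehydes.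
- The alkylidene pyrandione 17 must not be captured by a second molecule of 5.
- The ylide face must be controlled.
- Closure must go through the 4-oxygen.

The first two are met by a relay. An arenesulfinic acid traps the condensation product as sulfone 16. Carbonate then releases 17 and the ylide 18 together. Betaine 19 closes to 20.

**15 to benzyl bromide 11 and thiolane 14.** The S–C bond is cut. A preformed salt is preferred to alkylating the sulfide in the flask, which would expose the pyranone enolate to a benzyl bromide. Tetrafluoroborate is chosen as counter-ion so that the salt cannot revert to bromide and sulfide. The C2 symmetry of 14 makes both sulfur lone pairs equivalent, so one salt forms.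

**11 back to aldehyde 8.** Bromide 11 comes from alcohol 10, aldehyde 9 and 3,4-dihydroxybenzaldehyde 8 by functional-group changes only.

**14 back to diol 12.** Both C–S bonds are cut, leading to dimesylate 13 and commercial (2R,5R)-hexane-2,5-diol 12. Double inversion gives the (2S,5S) sulfide.

**5 to pyranone 3 and aldehyde 2.** The styryl C=C bond is cut, through carbinol 4. A cross-coupling at C6 would need a halopyranone and a metal catalyst. The lateral aldol of the dianion of 3 uses the commodity pyranone directly and leaves the enol free, as the key step needs it. Aldehyde 2 is the silyl ether of 4-hydroxybenzaldehyde 1.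

**7 to ether 6 and pyranone 3.** The aldehyde oxygen is removed (C–H oxidation of the 6-methyl group), then the O-alkyl bond is cut. Both pyranone halves of the target thus descend from 3. Building the ring around a pre-oxidised carbon would be longer.

## Roads not taken

**Alternative 1: ring A by oxidative ring contraction.**
- Cut: C3–C3a, traced back to a six-membered ketone ring in (2S)-2-(3,4-diacetoxyphenyl)-7-methyl-2,3-dihydro-4H,5H-pyrano[3,2-c]pyran-4,5-dione A1.
- Forward step: PhI(OAc)2, a trivalent iodine reagent, in acidic trimethyl orthoformate. The ring-fusion carbon shifts from the ketone carbon to the neighbouring CH2, giving methyl (2S,3S)-2-(3,4-diacetoxyphenyl)-6-methyl-4-oxo-2,3-dihydro-4H-furo[3,2-c]pyran-3-carboxylate A2.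
- Merits: the contraction is a dependable reaction of flavanone-type ketones and delivers trans. C2 is set beforehand in A1, so the absolute configuration rests on firmer ground than in the chosen plan. On that point this road is better.
- Weak points: A2 has only a methyl group on C6 and an ester on C3. The styryl arm needs a basic aldol condensation. Ring C needs an ester homologation and lactonisation next to an enolisable C3–H whose enolate can expel O1 and destroy both centres. The oxidant also forces acetates on the catechol and a later change of protecting groups.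
- Comparison: the chosen plan sets against the better stereochemical certainty a skeleton that is complete at the ring closure and one step from the target.

**Alternative 2: ring A by oxidative alkoxycarbonylative cyclisation.**
- Cut: O1–C7a and C3a–C4, leading to the alkynol (1S,2R,7E)-1-[3,4-bis(tert-butyldimethylsilyloxy)phenyl]-6-(tert-butyldimethylsilyloxy)-2-[(tert-butyldimethylsilyloxy)methyl]-8-[4-(tert-butyldimethylsilyloxy)phenyl]oct-7-en-3-yn-1-ol A3.
- Forward step: PdCl2(MeCN)2 with CuCl2 under CO in methanol. Divalent palladium activates the alkyne, the hydroxyl attacks 5-endo-dig, and CO insertion with methanolysis gives the dihydrofuran ester A4.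
- Merits: both stereocentres are made in an open chain by well-understood aldol-type chemistry and are not touched by the cyclisation, which runs under nearly neutral conditions. Stereocontrol is as good as or better than in the chosen plan.
- Weak points: rings B and C are both still missing after the key step. Ring B needs oxidation of the side-chain carbinol and enol lactonisation. Ring C has to be grown from the silyloxymethyl arm through an aldehyde that is epimerisable at C3 and can lose O1 by β-elimination. The linear sequence becomes long.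
- Comparison: the chosen plan gives up substrate-based stereocontrol for a much shorter route.

**Alternative 3: ring B last by rhodium C–H/alkyne annulation.**
- Cut: C7a–C7 and O5–C6. The partners are (4S,5S)-5-[3,4-bis(tert-butyldimethylsilyloxy)phenyl]-4-(methoxycarbonyl)-4,5-dihydrofuran-3-carboxylic acid A5 and the silylated enyne (E)-tert-butyldimethyl{4-[4-(trimethylsilyl)but-1-en-3-yn-1-yl]phenoxy}silane A6.
- Forward step: [Cp*RhCl2]2 with Ag2CO3. The carboxylate directs trivalent rhodium to the C7a–H bond, the alkyne inserts, and C–O bond formation closes ring B to the silylated furopyranone A7.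
- Merits: the route is as convergent as the chosen one. The sensitive styryl arm enters late, which is an advantage over carrying a styrylpyranone from the start. The silyl group settles the regiochemistry of insertion.
- Weak points: the silyl group must then be removed. Ring C must still be built from the C3 ester beside the acidic C3–H, as in Alternative 1. An enantioselective synthesis of A5, a β-alkoxyacrylic acid prone to ring opening, is a task of its own.
- Comparison: the chosen plan answers the late introduction of the styryl arm with ring C already in place at the coupling and a single step after it.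

Key step: step 12

Assumption: the sense of induction of the thiolane is taken from its benzylide epoxidations of aldehydes, where the (2R,5R) sulfide gives (S,S)-stilbene oxides. Carried over to the annulation, and allowing for the change of CIP ranking at the benzylic carbon, this calls for the (2S,5S) sulfide 14 to reach (2S,3S)-20. Should the sense prove opposite, the enantiomeric diol, equally available, would be used.

## Route

Step 1
Reactants: 1 4-hydroxybenzaldehyde
Product: 2 4-[(tert-butyldimethylsilyl)oxy]benzaldehyde
Conditions: TBSCl, imidazole, CH2Cl2, rt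
Reagents that add atoms: tert-butyldimethylsilyl chloride, CC(C)(C)[Si](C)(C)Cl
Why: Silyl ether formation at a phenol; the aryl silyl ether hides the acidic phenol from the strong base of step 2 and the carbonate of step 12 and is removed by fluoride at the end.

Step 2
Reactants: 3 4-hydroxy-6-methyl-2H-pyran-2-one; 2 4-[(tert-butyldimethylsilyl)oxy]benzaldehyde
Product: 4 6-{2-[4-(tert-butyldimethylsilyloxy)phenyl]-2-hydroxyethyl}-4-hydroxy-2H-pyran-2-one (racemic carbinol)
Conditions: LiN(iPr)2 (2.4 equiv), THF, −78 °C; then 2; AcOH, −78 °C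
Reagents that add atoms: none
Why: Aldol addition of the pyranone dianion: the first equivalent of amide takes the enol proton, the second the 6-methyl proton (vinylogous to the lactone carbonyl), and the more basic lateral carbanion adds to the aldehyde in preference to C3 or oxygen. The carbinol centre is destroyed in step 3, so its configuration does not matter.

Step 3
Reactants: 4 6-{2-[4-(tert-butyldimethylsilyloxy)phenyl]-2-hydroxyethyl}-4-hydroxy-2H-pyran-2-one
Product: 5 6-{(E)-2-[4-(tert-butyldimethylsilyloxy)phenyl]ethenyl}-4-hydroxy-2H-pyran-2-one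
Conditions: p-TsOH·H2O (cat.), toluene, 80 °C
Reagents that add atoms: none
Why: Acid-catalysed dehydration (E1) of a benzylic carbinol: the para-silyloxy group stabilises the cation and loss of the acidic CH2 proton gives the conjugated E-alkene, the thermodynamic isomer. Aryl silyl ethers tolerate catalytic sulfonic acid in a non-nucleophilic solvent.

Step 4
Reactants: 3 4-hydroxy-6-methyl-2H-pyran-2-one
Product: 6 6-methyl-4-[2-(trimethylsilyl)ethoxy]-2H-pyran-2-one
Conditions: Me3SiCH2CH2OH, PPh3, DIAD, THF, 0 °C to rt
Reagents that add atoms: 2-(trimethylsilyl)ethanol, C[Si](C)(C)CCO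
Why: Mitsunobu etherification of the acidic enol, which for 4-hydroxy-2-pyranones is known to alkylate the 4-oxygen and keep the 2-pyranone. The ether blocks the nucleophilic C3' and the acidic OH of the future ring C.

Step 5
Reactants: 6 6-methyl-4-[2-(trimethylsilyl)ethoxy]-2H-pyran-2-one
Product: 7 2-oxo-4-[2-(trimethylsilyl)ethoxy]-2H-pyran-6-carbaldehyde
Conditions: SeO2, 1,4-dioxane, 150 °C, sealed tube
Reagents that add atoms: selenium dioxide, O=[Se]=O
Why: Riley oxidation of the 6-methyl group, activated as the vinylogous α-position of the lactone; the same oxidation is known for the 4-methoxy analogue. An alkyl ether, unlike an acetal, should outlast hot selenous acid.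

Step 6
Reactants: 8 3,4-dihydroxybenzaldehyde
Product: 9 3,4-bis[(tert-butyldimethylsilyl)oxy]benzaldehyde
Conditions: TBSCl, imidazole, DMF, rt
Reagents that add atoms: tert-butyldimethylsilyl chloride, CC(C)(C)[Si](C)(C)Cl
Why: Double silyl ether formation at the catechol, which would otherwise be oxidised and would quench the ylide of step 12.

Step 7
Reactants: 9 3,4-bis[(tert-butyldimethylsilyl)oxy]benzaldehyde
Product: 10 {3,4-bis[(tert-butyldimethylsilyl)oxy]phenyl}methanol
Conditions: NaBH4, MeOH–THF, 0 °C
Reagents that add atoms: none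
Why: Hydride reduction of an aromatic aldehyde; the aryl silyl ethers are stable to borohydride at low temperature over a short reaction time.

Step 8
Reactants: 10 {3,4-bis[(tert-butyldimethylsilyl)oxy]phenyl}methanol
Product: 11 4-(bromomethyl)-1,2-bis[(tert-butyldimethylsilyl)oxy]benzene
Conditions: CBr4, PPh3, CH2Cl2, 0 °C
Reagents that add atoms: carbon tetrabromide, BrC(Br)(Br)Br
Why: Appel bromination under neutral conditions, which spares the silyl ethers. The electron-rich benzylic bromide would be used at once.

Step 9
Reactants: 12 (2R,5R)-hexane-2,5-diol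
Product: 13 (2R,5R)-hexane-2,5-diyl dimethanesulfonate
Conditions: MsCl, Et3N, CH2Cl2, −20 to 0 °C
Reagents that add atoms: methanesulfonyl chloride, CS(=O)(=O)Cl
Why: O-sulfonylation of both secondary alcohols; no bond to a stereocentre is touched, so the configuration is retained.

Step 10
Reactants: 13 (2R,5R)-hexane-2,5-diyl dimethanesulfonate
Product: 14 (2S,5S)-2,5-dimethylthiolane
Conditions: Na2S·9H2O, DMSO, rt
Reagents that add atoms: sodium sulfide, [Na+].[Na+].[S-2]
Why: Double SN2 displacement by sulfide, the second one intramolecular (5-exo-tet). Each carbon is inverted once, which turns the (2R,5R) diol skeleton into the (2S,5S) sulfide.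

Step 11
Reactants: 11 4-(bromomethyl)-1,2-bis[(tert-butyldimethylsilyl)oxy]benzene; 14 (2S,5S)-2,5-dimethylthiolane
Product: 15 (2S,5S)-1-{3,4-bis[(tert-butyldimethylsilyl)oxy]benzyl}-2,5-dimethylthiolan-1-ium tetrafluoroborate
Conditions: NaBF4, CH2Cl2–H2O, rt
Reagents that add atoms: sodium tetrafluoroborate, [Na+].F[B-](F)(F)F
Why: S-alkylation of the sulfide (SN2) with anion exchange; bromide leaves into the water layer, so the salt cannot revert. The C2 axis makes both sulfur lone pairs equivalent, so only one sulfonium salt can form.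

Step 12
Reactants: 5 6-{(E)-2-[4-(tert-butyldimethylsilyloxy)phenyl]ethenyl}-4-hydroxy-2H-pyran-2-one; 7 2-oxo-4-[2-(trimethylsilyl)ethoxy]-2H-pyran-6-carbaldehyde; 15 (2S,5S)-1-{3,4-bis[(tert-butyldimethylsilyl)oxy]benzyl}-2,5-dimethylthiolan-1-ium tetrafluoroborate
Product: 20 (2S,3S)-2-[3,4-bis(tert-butyldimethylsilyloxy)phenyl]-6-{(E)-2-[4-(tert-butyldimethylsilyloxy)phenyl]ethenyl}-3-{2-oxo-4-[2-(trimethylsilyl)ethoxy]-2H-pyran-6-yl}-2,3-dihydro-4H-furo[3,2-c]pyran-4-one, via sulfone adduct 16 (not isolated), via alkylidene pyrandione 17 (not isolated), via thiolanium ylide 18 (not isolated), via sulfonium enolate betaine 19 (not isolated)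
Conditions: p-TolSO2H, 4 Å MS, CH2Cl2, rt; then 15, Cs2CO3, CH2Cl2–MeCN, −20 °C to rt
Reagents that add atoms: none
Why: Under the sulfinic acid, C3 of 5 condenses with aldehyde 7 (Knoevenagel) and the acid adds to the alkylidene to give sulfone 16, the usual latent form of such oxa-dienes, so that neither free aldehyde (which a benzylic sulfonium ylide would epoxidise) nor a second molecule of 5 is on hand when the ylide appears. Cs2CO3 then expels sulfinate from the enolate of 16 (E1cB) to release 17 and deprotonates 15 to ylide 18, which adds to the exocyclic carbon of 17 (C2–C3) to give betaine 19; the enolate oxygen on C7a displaces the thiolane at the benzylic carbon with inversion (O1–C2, 5-exo-tet) and closes ring A, a formal (4+1) annulation. The closest known reactions are the base-mediated three-component coupling of cyclic 1,3-dicarbonyl compounds, aldehydes and onium ylides to trans-2,3-dihydrofurans and the chiral sulfonium ylide (4+1) annulations of ortho-quinone methides released from sulfones and of alkylidene 1,3-diketones. C2 is controlled by the C2-symmetric thiolane, which leaves one face of the ylide carbon open and whose sense is carried through the invertive displacement; C3 follows from the anti approach of the two large groups in the addition and from trans closure, trans also being the more stable ring. Closure through the 4-oxygen and not the lactone carbonyl oxygen is expected because it keeps the 2-pyranone of ring B, as hydroxypyranones and hydroxycoumarins do in such annulations, and closure through carbon would give a strained spirocyclopropane. The silyl ethers, the silylethyl ether and both pyranones should be inert to carbonate at low temperature when water is excluded.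

Step 13
Reactants: 20 (2S,3S)-2-[3,4-bis(tert-butyldimethylsilyloxy)phenyl]-6-{(E)-2-[4-(tert-butyldimethylsilyloxy)phenyl]ethenyl}-3-{2-oxo-4-[2-(trimethylsilyl)ethoxy]-2H-pyran-6-yl}-2,3-dihydro-4H-furo[3,2-c]pyran-4-one
Product: 21 (2S,3S)-2-(3,4-dihydroxyphenyl)-3-(4-hydroxy-2-oxo-2H-pyran-6-yl)-6-[(E)-2-(4-hydroxyphenyl)ethenyl]-2,3-dihydro-4H-furo[3,2-c]pyran-4-one
Conditions: TBAF, AcOH, THF, 0 °C to rt, argon
Reagents that add atoms: none
Why: Fluoride-induced desilylation: the three aryl silyl ethers are cleaved at silicon, and the silylethyl ether fragments by β-elimination to ethene, fluorotrimethylsilane and the pyranone enolate, a leaving group comparable to the carboxylate of a silylethyl ester. Acetic acid keeps the phenols protonated, so the catechol is not oxidised and the para-hydroxybenzylic C2–O1 bond is not opened through a quinone methide. No stereocentre is touched.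

## Compound list

1 | 4-hydroxybenzaldehyde | O=Cc1ccc(O)cc1 | starting material
2 | 4-[(tert-butyldimethylsilyl)oxy]benzaldehyde | O=Cc1ccc(O[Si](C)(C)C(C)(C)C)cc1 | intermediate
3 | 4-hydroxy-6-methyl-2H-pyran-2-one | Cc1cc(O)cc(=O)o1 | starting material
4 | 6-{2-[4-(tert-butyldimethylsilyloxy)phenyl]-2-hydroxyethyl}-4-hydroxy-2H-pyran-2-one (racemic) | O=c1cc(O)cc(CC(O)c2ccc(O[Si](C)(C)C(C)(C)C)cc2)o1 | intermediate
5 | 6-{(E)-2-[4-(tert-butyldimethylsilyloxy)phenyl]ethenyl}-4-hydroxy-2H-pyran-2-one | O=c1cc(O)cc(/C=C/c2ccc(O[Si](C)(C)C(C)(C)C)cc2)o1 | intermediate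
6 | 6-methyl-4-[2-(trimethylsilyl)ethoxy]-2H-pyran-2-one | Cc1cc(OCC[Si](C)(C)C)cc(=O)o1 | intermediate
7 | 2-oxo-4-[2-(trimethylsilyl)ethoxy]-2H-pyran-6-carbaldehyde | C[Si](C)(C)CCOc1cc(C=O)oc(=O)c1 | intermediate
8 | 3,4-dihydroxybenzaldehyde | O=Cc1ccc(O)c(O)c1 | starting material
9 | 3,4-bis[(tert-butyldimethylsilyl)oxy]benzaldehyde | O=Cc1ccc(O[Si](C)(C)C(C)(C)C)c(O[Si](C)(C)C(C)(C)C)c1 | intermediate
10 | {3,4-bis[(tert-butyldimethylsilyl)oxy]phenyl}methanol | OCc1ccc(O[Si](C)(C)C(C)(C)C)c(O[Si](C)(C)C(C)(C)C)c1 | intermediate
11 | 4-(bromomethyl)-1,2-bis[(tert-butyldimethylsilyl)oxy]benzene | BrCc1ccc(O[Si](C)(C)C(C)(C)C)c(O[Si](C)(C)C(C)(C)C)c1 | intermediate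
12 | (2R,5R)-hexane-2,5-diol | C[C@@H](O)CC[C@@H](C)O | starting material
13 | (2R,5R)-hexane-2,5-diyl dimethanesulfonate | C[C@@H](OS(C)(=O)=O)CC[C@@H](C)OS(C)(=O)=O | intermediate
14 | (2S,5S)-2,5-dimethylthiolane | C[C@H]1CC[C@H](C)S1 | intermediate
15 | (2S,5S)-1-{3,4-bis[(tert-butyldimethylsilyl)oxy]benzyl}-2,5-dimethylthiolan-1-ium tetrafluoroborate | C[C@H]1CC[C@H](C)[S+]1Cc1ccc(O[Si](C)(C)C(C)(C)C)c(O[Si](C)(C)C(C)(C)C)c1.F[B-](F)(F)F | intermediate
16 | 6-{(E)-2-[4-(tert-butyldimethylsilyloxy)phenyl]ethenyl}-4-hydroxy-3-{(4-methylbenzenesulfonyl)[2-oxo-4-(2-trimethylsilylethoxy)-2H-pyran-6-yl]methyl}-2H-pyran-2-one (racemic at the sulfonyl carbon; formed in the flask, not isolated) | O=c1c(C(S(=O)(=O)c3ccc(C)cc3)c4cc(OCC[Si](C)(C)C)cc(=O)o4)c(O)cc(/C=C/c2ccc(O[Si](C)(C)C(C)(C)C)cc2)o1 | intermediate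
17 | 6-{(E)-2-[4-(tert-butyldimethylsilyloxy)phenyl]ethenyl}-3-{[2-oxo-4-(2-trimethylsilylethoxy)-2H-pyran-6-yl]methylidene}-2H-pyran-2,4(3H)-dione (exocyclic alkene geometry not fixed; formed in the flask, not isolated) | O=C1OC(/C=C/c2ccc(O[Si](C)(C)C(C)(C)C)cc2)=CC(=O)C1=Cc3cc(OCC[Si](C)(C)C)cc(=O)o3 | intermediate
18 | {3,4-bis[(tert-butyldimethylsilyl)oxy]phenyl}[(2S,5S)-2,5-dimethylthiolan-1-ium-1-yl]methanide (sulfonium ylide; formed in the flask, not isolated) | C[C@H]1CC[C@H](C)[S+]1[CH-]c1ccc(O[Si](C)(C)C(C)(C)C)c(O[Si](C)(C)C(C)(C)C)c1 | intermediate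
19 | betaine: (2S,5S)-2,5-dimethylthiolan-1-ium bonded through sulfur to the benzylic carbon (R, the future C2) of a 1-aryl-2-(pyranon-6-yl)ethyl unit whose second carbon (the future C3, R here by CIP ranking) carries the 4-oxido-2-oxo-6-styryl-2H-pyran-3-yl group (formed in the flask, not isolated) | C[Si](C)(C)CCOc1cc([C@H]([C@@H]([S+]2[C@@H](C)CC[C@@H]2C)c2ccc(O[Si](C)(C)C(C)(C)C)c(O[Si](C)(C)C(C)(C)C)c2)c3c([O-])cc(/C=C/c4ccc(O[Si](C)(C)C(C)(C)C)cc4)oc3=O)oc(=O)c1 | intermediate
20 | (2S,3S)-2-[3,4-bis(tert-butyldimethylsilyloxy)phenyl]-6-{(E)-2-[4-(tert-butyldimethylsilyloxy)phenyl]ethenyl}-3-{2-oxo-4-[2-(trimethylsilyl)ethoxy]-2H-pyran-6-yl}-2,3-dihydro-4H-furo[3,2-c]pyran-4-one | C[Si](C)(C)CCOc1cc([C@H]2c3c(cc(/C=C/c4ccc(O[Si](C)(C)C(C)(C)C)cc4)oc3=O)O[C@@H]2c2ccc(O[Si](C)(C)C(C)(C)C)c(O[Si](C)(C)C(C)(C)C)c2)oc(=O)c1 | intermediate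
21 | (2S,3S)-2-(3,4-dihydroxyphenyl)-3-(4-hydroxy-2-oxo-2H-pyran-6-yl)-6-[(E)-2-(4-hydroxyphenyl)ethenyl]-2,3-dihydro-4H-furo[3,2-c]pyran-4-one | O=c1cc(O)cc([C@H]2c3c(cc(/C=C/c4ccc(O)cc4)oc3=O)O[C@@H]2c2ccc(O)c(O)c2)o1 | target

## Step count and risks

Total step count: 13. Longest linear sequence: 6 steps (8 → 9 → 10 → 11 → 15 → 20 → 21, steps 6, 7, 8, 11, 12, 13).

**Step 12 (key step).**
- What may go wrong: the thiolane ylide may discriminate poorly between its faces toward so reactive an acceptor. The ylide-derived configuration may also erode if the electron-rich benzylic sulfonium ionises before the enolate closes. Benzyl transfer from 15 to sulfinate or to enolate oxygen may consume the salt.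
- Fallback: reagent control is given up for resolution. The fallback sets out from 11, with 5 and 7 as before. Bromide 11 is alkylated with tetrahydrothiophene (NaBF4, CH2Cl2–H2O) to 1-{3,4-bis[(tert-butyldimethylsilyl)oxy]benzyl}thiolan-1-ium tetrafluoroborate F1. Under the relay conditions of step 12, carbonate turns it into the achiral ylide {3,4-bis[(tert-butyldimethylsilyl)oxy]phenyl}(thiolan-1-ium-1-yl)methanide F2. F2 adds to 17 to give the racemic thiolanium enolate betaine F3, which closes to the racemic trans product, that is 20 together with its (2R,3R) enantiomer F4. Preparative chromatography on a chiral stationary phase separates the two, and the route is rejoined at 20.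

**Step 5.**
- What may go wrong: acid-induced fragmentation of the silylethyl ether in hot selenous acid, over-oxidation to the carboxylic acid, or stalling at the carbinol stage.
- Fallback: the aldehyde is made by alkene cleavage, setting out from 5. Mitsunobu etherification of 5 with 2-(trimethylsilyl)ethanol gives 6-{(E)-2-[4-(tert-butyldimethylsilyloxy)phenyl]ethenyl}-4-[2-(trimethylsilyl)ethoxy]-2H-pyran-2-one F5. OsO4 (catalytic) with NaIO4 and 2,6-lutidine in dioxane–water dihydroxylates the styryl double bond to the diol 6-{2-[4-(tert-butyldimethylsilyloxy)phenyl]-1,2-dihydroxyethyl}-4-[2-(trimethylsilyl)ethoxy]-2H-pyran-2-one F6, which is cleaved in the flask. The route is rejoined at 7, and aldehyde 2 is returned for reuse.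

**Step 2.**
- What may go wrong: incomplete formation of the dianion, so that the monoanion reacts at C3 or oxygen, and retro-aldol cleavage on quenching.
- Fallback: the pyranone ring is built instead of being extended, setting out from 2. Wittig olefination of 2 with Ph3P=CHC(O)N(OMe)Me gives the Weinreb amide (E)-3-[4-(tert-butyldimethylsilyloxy)phenyl]-N-methoxy-N-methylprop-2-enamide F7. Acylation of the dianion of methyl acetoacetate (NaH, then n-BuLi, THF) with F7 gives methyl (E)-7-[4-(tert-butyldimethylsilyloxy)phenyl]-3,5-dioxohept-6-enoate F8. DBU in warm toluene lactonises F8, and the route is rejoined at 5, replacing steps 2 and 3.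

**Step 13.**
- What may go wrong: slow fragmentation of the silylethyl ether under buffered fluoride would force more basic conditions. Phenoxide-driven opening of C2–O1 would then cause epimerisation at C2, and the catecholate would be oxidised by air.
- Fallback: the two kinds of group are removed separately, setting out from 20. KHF2 in methanol cleaves only the three aryl silyl ethers and gives (2S,3S)-2-(3,4-dihydroxyphenyl)-6-[(E)-2-(4-hydroxyphenyl)ethenyl]-3-{2-oxo-4-[2-(trimethylsilyl)ethoxy]-2H-pyran-6-yl}-2,3-dihydro-4H-furo[3,2-c]pyran-4-one F9. Trifluoroacetic acid in CH2Cl2 at 0 °C then removes the silylethyl group by acidolysis, and the route is rejoined at 21.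

## Further compounds

F1 | step 12 | 1-{3,4-bis[(tert-butyldimethylsilyl)oxy]benzyl}thiolan-1-ium tetrafluoroborate | C1CC[S+](C1)Cc1ccc(O[Si](C)(C)C(C)(C)C)c(O[Si](C)(C)C(C)(C)C)c1.F[B-](F)(F)F
F2 | step 12 | {3,4-bis[(tert-butyldimethylsilyl)oxy]phenyl}(thiolan-1-ium-1-yl)methanide | [CH-](c1ccc(O[Si](C)(C)C(C)(C)C)c(O[Si](C)(C)C(C)(C)C)c1)[S+]1CCCC1
F3 | step 12 | racemic thiolanium enolate betaine from F2 and 17 | C[Si](C)(C)CCOc1cc(C(C([S+]2CCCC2)c2ccc(O[Si](C)(C)C(C)(C)C)c(O[Si](C)(C)C(C)(C)C)c2)c3c([O-])cc(/C=C/c4ccc(O[Si](C)(C)C(C)(C)C)cc4)oc3=O)oc(=O)c1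
F4 | step 12 | (2R,3R) enantiomer of 20 | C[Si](C)(C)CCOc1cc([C@@H]2c3c(cc(/C=C/c4ccc(O[Si](C)(C)C(C)(C)C)cc4)oc3=O)O[C@H]2c2ccc(O[Si](C)(C)C(C)(C)C)c(O[Si](C)(C)C(C)(C)C)c2)oc(=O)c1
F5 | step 5 | 6-{(E)-2-[4-(tert-butyldimethylsilyloxy)phenyl]ethenyl}-4-[2-(trimethylsilyl)ethoxy]-2H-pyran-2-one | C[Si](C)(C)CCOc1cc(/C=C/c2ccc(O[Si](C)(C)C(C)(C)C)cc2)oc(=O)c1
F6 | step 5 | 6-{2-[4-(tert-butyldimethylsilyloxy)phenyl]-1,2-dihydroxyethyl}-4-[2-(trimethylsilyl)ethoxy]-2H-pyran-2-one (racemic, not isolated) | C[Si](C)(C)CCOc1cc(C(O)C(O)c2ccc(O[Si](C)(C)C(C)(C)C)cc2)oc(=O)c1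
F7 | step 2 | (E)-3-[4-(tert-butyldimethylsilyloxy)phenyl]-N-methoxy-N-methylprop-2-enamide | CON(C)C(=O)/C=C/c1ccc(O[Si](C)(C)C(C)(C)C)cc1
F8 | step 2 | methyl (E)-7-[4-(tert-butyldimethylsilyloxy)phenyl]-3,5-dioxohept-6-enoate | COC(=O)CC(=O)CC(=O)/C=C/c1ccc(O[Si](C)(C)C(C)(C)C)cc1
F9 | step 13 | (2S,3S)-2-(3,4-dihydroxyphenyl)-6-[(E)-2-(4-hydroxyphenyl)ethenyl]-3-{2-oxo-4-[2-(trimethylsilyl)ethoxy]-2H-pyran-6-yl}-2,3-dihydro-4H-furo[3,2-c]pyran-4-one | C[Si](C)(C)CCOc1cc([C@H]2c3c(cc(/C=C/c4ccc(O)cc4)oc3=O)O[C@@H]2c2ccc(O)c(O)c2)oc(=O)c1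
A1 | alternative 1 | (2S)-2-(3,4-diacetoxyphenyl)-7-methyl-2,3-dihydro-4H,5H-pyrano[3,2-c]pyran-4,5-dione | CC1=CC2=C(C(=O)C[C@@H](c3ccc(OC(C)=O)c(OC(C)=O)c3)O2)C(=O)O1
A2 | alternative 1 | methyl (2S,3S)-2-(3,4-diacetoxyphenyl)-6-methyl-4-oxo-2,3-dihydro-4H-furo[3,2-c]pyran-3-carboxylate | COC(=O)[C@H]2c3c(cc(C)oc3=O)O[C@@H]2c2ccc(OC(C)=O)c(OC(C)=O)c2
A3 | alternative 2 | (1S,2R,7E)-1-[3,4-bis(tert-butyldimethylsilyloxy)phenyl]-6-(tert-butyldimethylsilyloxy)-2-[(tert-butyldimethylsilyloxy)methyl]-8-[4-(tert-butyldimethylsilyloxy)phenyl]oct-7-en-3-yn-1-ol (C6 not assigned) | CC(C)(C)[Si](C)(C)OC[C@H]([C@H](O)c2ccc(O[Si](C)(C)C(C)(C)C)c(O[Si](C)(C)C(C)(C)C)c2)C#CCC(O[Si](C)(C)C(C)(C)C)/C=C/c3ccc(O[Si](C)(C)C(C)(C)C)cc3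
A4 | alternative 2 | methyl (4R,5S)-5-[3,4-bis(tert-butyldimethylsilyloxy)phenyl]-2-{(E)-2-(tert-butyldimethylsilyloxy)-4-[4-(tert-butyldimethylsilyloxy)phenyl]but-3-en-1-yl}-4-[(tert-butyldimethylsilyloxy)methyl]-4,5-dihydrofuran-3-carboxylate | CC(C)(C)[Si](C)(C)OC[C@H]2C(C(=O)OC)=C(CC(O[Si](C)(C)C(C)(C)C)/C=C/c3ccc(O[Si](C)(C)C(C)(C)C)cc3)O[C@@H]2c2ccc(O[Si](C)(C)C(C)(C)C)c(O[Si](C)(C)C(C)(C)C)c2
A5 | alternative 3 | (4S,5S)-5-[3,4-bis(tert-butyldimethylsilyloxy)phenyl]-4-(methoxycarbonyl)-4,5-dihydrofuran-3-carboxylic acid | COC(=O)[C@H]1C(C(=O)O)=CO[C@@H]1c1ccc(O[Si](C)(C)C(C)(C)C)c(O[Si](C)(C)C(C)(C)C)c1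
A6 | alternative 3 | (E)-tert-butyldimethyl{4-[4-(trimethylsilyl)but-1-en-3-yn-1-yl]phenoxy}silane | C[Si](C)(C)C#C/C=C/c1ccc(O[Si](C)(C)C(C)(C)C)cc1
A7 | alternative 3 | methyl (2S,3S)-2-[3,4-bis(tert-butyldimethylsilyloxy)phenyl]-6-{(E)-2-[4-(tert-butyldimethylsilyloxy)phenyl]ethenyl}-4-oxo-7-(trimethylsilyl)-2,3-dihydro-4H-furo[3,2-c]pyran-3-carboxylate | COC(=O)[C@H]2c3c(c([Si](C)(C)C)c(/C=C/c4ccc(O[Si](C)(C)C(C)(C)C)cc4)oc3=O)O[C@@H]2c2ccc(O[Si](C)(C)C(C)(C)C)c(O[Si](C)(C)C(C)(C)C)c2
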